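The rate constants stand for no real mixture; the flask was simulated.

We want G.E.

all flasks: time 5.0 h

| run | G | E | temperature | remark |
|---|---|---|---|---|
| ash | 49 mM (fed, over 3.0 h) | 1.50 equiv | 80 °C | all else is in the flask from the start; the feed brings no volume worth counting |
| alder | 49 mM (fed, over 50 min) | 1.50 equiv | 80 °C | all else is in the flask from the start; the feed brings no volume worth counting |
| maple | 49 mM | 1.50 equiv |  | everything together at the start at 60 °C, warmed to 80 °C at 3.0 h |
| larch | 49 mM | 1.50 equiv | 80 °C | everything together at the start |
| oak | 49 mM | 1.50 equiv (fed, over 3.0 h) |  | the addition at 60 °C, then warmed to 80 °C; the feed brings no volume worth counting |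

    G + E → G.E (k1 = 5.59 L mol⁻¹ h⁻¹, Ea1 = 93.0 kJ mol⁻¹)
    E + G.E → E.G.E (k2 = 2.11 L mol⁻¹ h⁻¹, Ea2 = 95.0 kJ mol⁻¹)
    E + E.G.E → Z (k3 = 2.04 L mol⁻¹ h⁻¹, Ea3 = 70.0 kJ mol⁻¹)
    2 E → E2 (k4 = 0.902 L mol⁻¹ h⁻¹, Ea4 = 81.0 kJ mol⁻¹)
    D ⇌ G.E, rate k5*(cs5 - [G.E]) while solid is left; crystals form when [G.E] > cs5 (cs5 = 4.7 mM, k5 = 2.02 h⁻¹)
    G.E → X (k6 = 0.126 h⁻¹, Ea6 = 125 kJ mol⁻¹)
    (constants at 80 °C)

- for G.E the D are counted in
- two of one species on the left: rate k times its square, two consumed each time
- as a solid, counted per litre of solution: D
- the constants hold at 80 °C; other temperatures follow from the activation energies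

1. the flask that comes out highest in amount of G.E, in percent of the G charged, or "all alike" when all lie within 1.5 percentage points (ash / alder / maple / larch / oak / all alike)
2. G.E at the end, in percent of the G charged, ash
3. G.E at the end, in percent of the G charged, alder
4. G.E at the end, in percent of the G charged, maple
5. G.E at the end, in percent of the G charged, larch
6. G.E at the end, in percent of the G charged, oak

Which numbers must we know well? The constant of the first step comes first. In larch, at charged concentrations, G has a half-life of 1.7 h, shorter than the run, and G falls pseudo-first-order at a given [E], so this constant acts through an exponent. The loss of E to E2 counts as well. At the start of larch, E goes to G 2.1 times as fast as to E2, so that constant moves mean [E]. The steps that consume G.E count too, and we do not rank them below that loss. We take dissolved [G.E] to stay near the solubility 4.7 mM while D stands, far below the charge of G, and we reckon the share of these steps below. The third step acts on E.G.E, so we leave it out.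

Now the numbers, for larch. [E] starts at 73.5 mM. Held there, it gives an exponent of 2.05, so 12.9% of G is left. We put that answer back. G would use 42.7 mM of E, and E2 would take a further share at the starting ratio of 2.07, so [E] ends at 10.1 mM. Mean [E] is then 41.8 mM. The contact number, the first-step constant times mean [E] times the contact time, is 1.17, and G left is e to the minus that number, 31.0%. Steps on dissolved G.E take 10.3% of the charge, so we commit to 58.6% G.E in larch. Larch also keeps G and E together hot for longer than alder, ash, maple or oak, so we rank it above them.

The forecast also names larch. It gives 52% for larch, from 47% to 57%, then 50% for alder, 42.5% for maple, 42% for ash and 39% for oak, holding that “conversion rather than selectivity sets the ranking”. Our larch figure lies above its high end.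

The simulation gives larch highest at 52.3%, then alder 49.6%, maple 41.7%, ash 40.6% and oak 40.0%. The forecast stands on every count. In larch, G left is 33.7% against our 31.0%, and our G.E is 6.3 percentage points high.

The neighbouring flask is larch with 0.380 equiv of E, 18.6 mM at the start. Its first round has an exponent of 0.520 and asks for 22.3 mM of E, more than the charge. E is the limiting reagent here, so we put its end value at zero in the mean. The contact number drops to 0.260, which is 0.222 of the larch value 1.17. That gives G left 77.1% and G.E 15.9%. The flask ends with G 75.4%, E 27.3% of its own charge, and G.E 17.8%.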